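## The problem

Target 12 is a 1,4-benzodioxane neolignan. A 2,3-dihydro-1,4-benzodioxine (dioxane ring B fused to arene ring C) carries a 3,4,5-trimethoxyphenyl group (ring A) at C2, a methyl group at C3, a methoxy group at C5 and an (E)-3-hydroxyprop-1-enyl chain at C7. The two ring oxygens are not equivalent: O4, bonded to the methyl-bearing C3, lies next to the C5 methoxy group, whereas O1, bonded to the benzylic C2, lies next to the unsubstituted C8. A synthesis from a catechol-type ring C therefore has to tell these oxygens apart. C2 and C3 are adjacent stereocentres, both R, with aryl and methyl trans (both equatorial, the more stable arrangement). C3 is an ordinary secondary ether carbon that can be taken from the chiral pool; C2 is benzylic to an electron-rich ring and can epimerise through its cation, so it is best set late and under the control of C3. The cinnamyl-type allylic alcohol is sensitive to acid and to quinone oxidants, and the C2–O1 benzylic ether ionises under strong acid, so the chain should be completed last and the closing steps kept mild. Two features make a short route possible. The C2–H bond is benzylic to ring A, whose para methoxy group stabilises a cation at C2, so O1–C2 can be made in place of a C–H bond. Ring C without its chain is the trioxygenated benzoate pattern of methyl gallate 5, in which the two hydroxyls flanking the 4-oxygen are equivalent.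

## Retrosynthesis

**Target 12 to ester 8.** The side chain is taken back first. Alcohol 12 is the 1,2-reduction product of (E)-enoate 11. Enoate 11 is the olefination product of aldehyde 10, which comes through benzylic alcohol 9 from methyl ester 8. The bond cut is the side-chain C=C bond. The neighbouring cut between C7 and the chain would need a halogenated ring C and a cross-coupling, whereas the carboxyl carbon of a benzoate already sits at C7. Ester 8 lacks the alkene and the free alcohol, the two groups an oxidant or an acid would attack, so the ring-forming chemistry can be done before they exist. The forward steps must give the E alkene and reduce the enoate without saturating it.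

**Ester 8 to phenol 7.** The O–CH3 bond at C5 is cut. A free hydroxyl at C5 is exactly what remains when one of two equivalent phenols has been used to close the ring, so this cut lets ring C descend from a symmetric precursor. The forward step is a methylation of the only hydroxyl in 7 and raises no selectivity question.

**Phenol 7 to diphenol 6.** The O1–C2 bond is cut and C2 goes back to a CH2 group, so the forward step replaces a benzylic C–H bond by a C–O bond with a quinone oxidant. Of the four C–O bonds of the dioxane this is the one to cut:
- Cutting O4–C3 would mean a ring-closing SN2 at a secondary carbon with a labile benzylic stereocentre at C2 already in place.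
- Cutting the aryl–oxygen bonds would need a halogenated ring C and metal-catalysed C–O coupling.
- The O1–C2 cut uses the inherent reactivity next to ring A and lets C3 direct C2.

Precursor 6 has one ring, one stereocentre and one skeletal bond fewer. Its two hydroxyls are interchanged by rotation about the aryl–O4 bond, so the usual regiochemistry problem does not arise. The forward reaction must abstract hydride from the CH2 group of ring A in preference to oxidising the phenolic ring C, must stop after one oxidation, and must close to the trans isomer.

**Diphenol 6 to alcohol 4 and methyl gallate 5.** The O4–C3 bond is cut on its alkyl side. The cut on the aryl side would demand nucleophilic aromatic substitution on an electron-rich ring; the alkyl-side cut gives a phenol and a secondary alcohol that can be joined under Mitsunobu conditions. Methyl gallate 5 is commercial and its 4-hydroxyl, para to the ester, is the most acidic of the three, so no protecting group should be needed. Because the Mitsunobu reaction inverts, the (R) centre of 6 requires the (S) alcohol 4. The forward reaction must alkylate O4 only and must substitute faster than the activated alcohol eliminates.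

**Alcohol 4 to bromide 1 and epoxide 2.** The aryl–CH2 bond is cut, giving the Grignard reagent 3 of bromide 1 and (S)-propylene oxide 2. The neighbouring cut between CH2 and the carbinol carbon would need an enantioselective C–C bond formation. This cut buys the stereocentre ready-made, because attack at the CH2 terminus of 2 leaves the C–O bond of the stereocentre untouched. Both 1 and 2 are commercial. The forward reaction must open the epoxide only at the unsubstituted carbon.

## Roads not taken

**Alternative 1:** Ring C is cut at C4a–C5 and C6–C7, leading back to the dioxane-fused 2-pyranone aldehyde A1 and 1,1-dimethoxyethene A2. In the forward direction A1 acts as the diene: A2 adds across the pyranone C3 and C6 positions, the bridged lactone expels CO2, and loss of methanol gives aldehyde A3, which is the same compound as 10.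
- Merits: ring C is formed with the C5 methoxy group in place and the C7 carbon at the aldehyde level. A3 is two steps from 12, against four from 7, so on the end game this road is shorter and the chosen plan cannot match it there. The polarity of the lactone (the nucleophilic CH2 of A2 bonding to pyranone C6) also predicts the correct placement of the methoxy group.
- Weak points: A1 is not an available heterocycle. A 3,4-dioxygenated 2-pyranone-6-carbaldehyde must be built and the chiral diol unit attached with the benzylic oxygen on pyranone C4 and the other on C3, which is the catechol regiochemistry problem again in a less familiar ring. The two alkoxy groups make the diene less electron-poor and so less reactive towards an electron-rich dienophile. The free aldehyde is itself a partner for a ketene acetal. The CO2 extrusion needs heat that a benzylic ether on an electron-rich ring may not tolerate.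
- Comparison: against the shorter end game the chosen plan sets a key precursor that is two steps from purchased materials and a ring C that is bought as an arene, not constructed.

**Alternative 2:** Three bonds of ring C (C4a–C8a, C5–C6, C7–C8) are cut at once. The precursors are the bis(ynol ether) A5, derived from diol A4, and methyl propiolate A6. Cp*RuCl(cod) would couple the two alkynyl ether units and insert A6 to give arene A7, closing ring C and the dioxane in one operation.
- Merits: both stereocentres come from A4, which asymmetric dihydroxylation would supply, and no bond to C2 or C3 is made or broken afterwards. In stereochemical security this road is better than the chosen one, which relies on C3 to direct C2. The key step also forms more bonds (three C–C bonds, two rings).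
- Weak points: ynol ethers of secondary alkyl groups with β-hydrogens fragment thermally to ketenes and alkenes, and one of them here is also benzylic. The two hydroxyls of A4 must be alkynylated differently, which costs protecting-group steps. The orientation of A6 relative to the silyl terminus must be controlled. A7 carries a trimethylsilyl group where the C5 methoxy group belongs, and an aryl C–Si to C–O exchange takes an ipso-halogenation and a metal-mediated C–O coupling, at least two further steps, before the same ester-to-propenol sequence.
- Comparison: the chosen plan answers the stereochemical advantage with the facts that trans is the favoured isomer and that the closure can equilibrate under acid. It is clearly ahead on step count and on the stability of its intermediates.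

**Alternative 3:** The dioxane is cut at O4–C4a and O1–C8a and ring C is taken back to a cyclohexane-1,3-dione. The partners are the mono-silyl ether A8 of diol A4 (benzylic oxygen protected) and diazo dione A9. Rh2(OAc)4 would generate the carbene of A9, which inserts into the free O–H bond of A8. Acid then removes the silyl group and condenses the benzylic hydroxyl onto one of the two equivalent ring carbonyls, giving vinylogous ester A10 as C7 epimers. Dehydrogenation to the phenol and methylation would lead to 8.
- Merits: the assignment of the two oxygens is fixed by which hydroxyl is free at the insertion, so regiochemistry is as unambiguous as in the chosen plan. Both stereocentres again come from A4 without any bond to them being broken, and no oxidant meets ring A while ring B forms. On these points it is equal or better.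
- Weak points: A8 requires silylation of the benzylic hydroxyl in preference to the less hindered one, or a protect–deprotect detour. Carbenes of cyclic 2-diazo-1,3-diones insert into secondary alcohols in competition with Wolff rearrangement. The acid condensation puts the benzylic C2–O bond at risk of ionisation. Ring C must finally be aromatised by a dehydrogenation that is no gentler than the oxidation in the chosen plan.
- Comparison: counting A4, A8, A9, the key step, aromatisation and methylation, this road reaches 8 in roughly twice as many steps as the chosen one. Against its stereochemical security the chosen plan sets brevity and a ring C that is aromatic throughout.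

Key step: step 3

Remark on the chemistry: positions are numbered as in 2,3-dihydro-1,4-benzodioxine. The 4-hydroxyl of methyl gallate is assumed to be the most acidic and therefore the site of Mitsunobu alkylation. Epoxide 2 is assumed to be used at its commercial enantiomeric purity, since no later step can raise the purity at C3.

## Route

Step 1
Reactants: 1 5-bromo-1,2,3-trimethoxybenzene; 2 (2S)-2-methyloxirane ((S)-propylene oxide)
Product: 4 (2S)-1-(3,4,5-trimethoxyphenyl)propan-2-ol, via (3,4,5-trimethoxyphenyl)magnesium bromide 3 (not isolated)
Conditions: Mg, THF, reflux; then CuI (10 mol %), 2, THF, −30 → 0 °C; aq. NH4Cl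
Reagents that add atoms: none
Why: Copper-catalysed opening of a terminal epoxide by an aryl Grignard reagent proceeds by SN2 attack at the unsubstituted CH2 group. The C–O bond of the stereocentre is not touched, so the (S) configuration of 2 is carried into 4.

Step 2
Reactants: 4 (2S)-1-(3,4,5-trimethoxyphenyl)propan-2-ol; 5 methyl 3,4,5-trihydroxybenzoate (methyl gallate)
Product: 6 methyl 3,5-dihydroxy-4-{[(2R)-1-(3,4,5-trimethoxyphenyl)propan-2-yl]oxy}benzoate
Conditions: PPh3, DIAD, THF, 0 °C → rt
Reagents that add atoms: none
Why: Mitsunobu etherification: the 4-hydroxyl of 5, para to the ester, is the most acidic and is the one deprotonated by the PPh3/DIAD betaine. Its phenoxide displaces the alkoxyphosphonium ion of 4 by SN2 with inversion, turning the (S) carbinol into the (R) aryl ether centre that becomes C3.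

Step 3
Reactants: 6 methyl 3,5-dihydroxy-4-{[(2R)-1-(3,4,5-trimethoxyphenyl)propan-2-yl]oxy}benzoate
Product: 7 methyl (2R,3R)-5-hydroxy-3-methyl-2-(3,4,5-trimethoxyphenyl)-2,3-dihydro-1,4-benzodioxine-7-carboxylate
Conditions: DDQ (1.05 equiv), 4 Å MS, ClCH2CH2Cl, 0 °C → rt
Reagents that add atoms: none
Why: DDQ (2,3-dichloro-5,6-dicyano-1,4-benzoquinone) forms a charge-transfer complex with the trimethoxyphenyl ring of 6 and removes hydride from the benzylic CH2 group, giving a cation at C2 that the para methoxy group stabilises as a quinoid oxocarbenium ion, with the reduced quinone anion as counter-ion. One of the two flanking phenols, which are interchanged by rotation about the aryl–O4 bond and therefore lead to the same product, adds to the cation and the quinone anion takes up the proton, so the net change is a cross-dehydrogenative C–O coupling. The closest known reaction type is the DDQ-mediated oxidative cyclisation of phenols onto benzylic C–H bonds of alkoxyarenes, as in the conversion of 2-(3-arylpropyl)phenols into flavans. The dioxane ring closes in the 6-exo-trig mode, the oxygen attacking the trigonal C2 whose cationic π bond to ring A lies outside the new ring. The new stereocentre C2 is controlled by C3: the cation holds the C3–H bond in the plane of the aryl-conjugated system to avoid allylic 1,3-strain, the tethered phenol arrives on the face that carries O4, and the chair-like transition state with methyl and aryl both pseudo-equatorial leads to the trans (2R,3R) isomer; because 7 can re-ionise at C2 in the presence of the acidic hydroquinone, any cis isomer should also drain to the more stable trans one. The step needs selectivity for ring A over ring C and for a single oxidation: the ester lowers the electron density of ring C, which has no ortho- or para-dihydroxy pattern that could go to a quinone, O1 in 7 is an aryl ether oxygen that assists a second hydride loss at C2 only weakly, and the oxidant is limited to about one equivalent. Molecular sieves keep water from trapping the cation as a benzylic alcohol.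

Step 4
Reactants: 7 methyl (2R,3R)-5-hydroxy-3-methyl-2-(3,4,5-trimethoxyphenyl)-2,3-dihydro-1,4-benzodioxine-7-carboxylate
Product: 8 methyl (2R,3R)-5-methoxy-3-methyl-2-(3,4,5-trimethoxyphenyl)-2,3-dihydro-1,4-benzodioxine-7-carboxylate
Conditions: MeI, K2CO3, DMF, rt
Reagents that add atoms: iodomethane, CI
Why: Williamson O-methylation of the single phenol of 7. The phenoxide formed by K2CO3 is the only nucleophile present and neither stereocentre is affected.

Step 5
Reactants: 8 methyl (2R,3R)-5-methoxy-3-methyl-2-(3,4,5-trimethoxyphenyl)-2,3-dihydro-1,4-benzodioxine-7-carboxylate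
Product: 9 [(2R,3R)-5-methoxy-3-methyl-2-(3,4,5-trimethoxyphenyl)-2,3-dihydro-1,4-benzodioxin-7-yl]methanol
Conditions: LiAlH4, THF, 0 °C; H2O, aq. NaOH
Reagents that add atoms: none
Why: Hydride reduction of the aryl methyl ester to the benzylic alcohol. The aryl and alkyl ethers, including the C2–O1 benzylic ether, are inert to LiAlH4 under basic work-up.

Step 6
Reactants: 9 [(2R,3R)-5-methoxy-3-methyl-2-(3,4,5-trimethoxyphenyl)-2,3-dihydro-1,4-benzodioxin-7-yl]methanol
Product: 11 ethyl (2E)-3-[(2R,3R)-5-methoxy-3-methyl-2-(3,4,5-trimethoxyphenyl)-2,3-dihydro-1,4-benzodioxin-7-yl]prop-2-enoate, via 7-carbaldehyde 10 (not isolated)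
Conditions: MnO2 (10 equiv), Ph3P=CHCO2Et (1.2 equiv), CH2Cl2, rt
Reagents that add atoms: ethyl (triphenylphosphoranylidene)acetate, CCOC(=O)C=P(c1ccccc1)(c1ccccc1)c1ccccc1
Why: Tandem oxidation–Wittig reaction: MnO2 oxidises the benzylic alcohol to aldehyde 10, which is intercepted as it forms by the stabilised ylide. Stabilised ylides give the (E)-enoate with aromatic aldehydes.

Step 7
Reactants: 11 ethyl (2E)-3-[(2R,3R)-5-methoxy-3-methyl-2-(3,4,5-trimethoxyphenyl)-2,3-dihydro-1,4-benzodioxin-7-yl]prop-2-enoate
Product: 12 (2E)-3-[(2R,3R)-5-methoxy-3-methyl-2-(3,4,5-trimethoxyphenyl)-2,3-dihydro-1,4-benzodioxin-7-yl]prop-2-en-1-ol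
Conditions: i-Bu2AlH (2.5 equiv), CH2Cl2, −78 °C; aq. potassium sodium tartrate
Reagents that add atoms: none
Why: i-Bu2AlH reduces α,β-unsaturated esters by 1,2-addition to the allylic alcohol and leaves the C=C bond alone, so the E geometry is kept. The neutral tartrate work-up protects the acid-sensitive cinnamyl alcohol and the benzylic ether.

## Compound list

1 | 5-bromo-1,2,3-trimethoxybenzene | COc1cc(Br)cc(OC)c1OC | starting material
2 | (2S)-2-methyloxirane ((S)-propylene oxide) | C[C@H]1CO1 | starting material
3 | (3,4,5-trimethoxyphenyl)magnesium bromide | COc1cc([Mg]Br)cc(OC)c1OC | intermediate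
4 | (2S)-1-(3,4,5-trimethoxyphenyl)propan-2-ol | C[C@H](O)Cc1cc(OC)c(OC)c(OC)c1 | intermediate
5 | methyl 3,4,5-trihydroxybenzoate (methyl gallate) | COC(=O)c1cc(O)c(O)c(O)c1 | starting material
6 | methyl 3,5-dihydroxy-4-{[(2R)-1-(3,4,5-trimethoxyphenyl)propan-2-yl]oxy}benzoate | COC(=O)c1cc(O)c(O[C@H](C)Cc2cc(OC)c(OC)c(OC)c2)c(O)c1 | intermediate
7 | methyl (2R,3R)-5-hydroxy-3-methyl-2-(3,4,5-trimethoxyphenyl)-2,3-dihydro-1,4-benzodioxine-7-carboxylate | COC(=O)c1cc(O)c2O[C@H](C)[C@@H](c3cc(OC)c(OC)c(OC)c3)Oc2c1 | intermediate
8 | methyl (2R,3R)-5-methoxy-3-methyl-2-(3,4,5-trimethoxyphenyl)-2,3-dihydro-1,4-benzodioxine-7-carboxylate | COC(=O)c1cc(OC)c2O[C@H](C)[C@@H](c3cc(OC)c(OC)c(OC)c3)Oc2c1 | intermediate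
9 | [(2R,3R)-5-methoxy-3-methyl-2-(3,4,5-trimethoxyphenyl)-2,3-dihydro-1,4-benzodioxin-7-yl]methanol | OCc1cc(OC)c2O[C@H](C)[C@@H](c3cc(OC)c(OC)c(OC)c3)Oc2c1 | intermediate
10 | (2R,3R)-5-methoxy-3-methyl-2-(3,4,5-trimethoxyphenyl)-2,3-dihydro-1,4-benzodioxine-7-carbaldehyde | O=Cc1cc(OC)c2O[C@H](C)[C@@H](c3cc(OC)c(OC)c(OC)c3)Oc2c1 | intermediate
11 | ethyl (2E)-3-[(2R,3R)-5-methoxy-3-methyl-2-(3,4,5-trimethoxyphenyl)-2,3-dihydro-1,4-benzodioxin-7-yl]prop-2-enoate | CCOC(=O)/C=C/c1cc(OC)c2O[C@H](C)[C@@H](c3cc(OC)c(OC)c(OC)c3)Oc2c1 | intermediate
12 | (2E)-3-[(2R,3R)-5-methoxy-3-methyl-2-(3,4,5-trimethoxyphenyl)-2,3-dihydro-1,4-benzodioxin-7-yl]prop-2-en-1-ol | OC/C=C/c1cc(OC)c2O[C@H](C)[C@@H](c3cc(OC)c(OC)c(OC)c3)Oc2c1 | target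

Total step count: 7
Longest linear sequence: 7 steps (1 → 4 → 6 → 7 → 8 → 9 → 11 → 12)

## Least certain steps

**Step 3 (key step).** The most likely failure is oxidation at the wrong place or beyond the intended stage.
- Hydride loss from a CH2 group with a β-aryloxy substituent is slower than from a simple 4-methoxybenzyl position, which gives the quinone time to attack the phenolic ring C.
- The C2–H bond of the product is benzylic and α to oxygen, so a second oxidation with loss of the C2 stereocentre is possible.
- Proton loss from C3 of the cation before trapping would erode the configuration at C3.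
- Incomplete trans selectivity is the smaller concern, because acid equilibration favours trans.

The fallback abandons C–H oxidation and generates the same C2 cation by ionising a benzylic alcohol, a known way to close trans-2-aryl-3-methyl-1,4-benzodioxanes. It sets out from bromide 1 and methyl gallate 5 and returns at 7. Grignard reagent 3 is acylated by (2S)-2-[(tert-butyldimethylsilyl)oxy]-N-methoxy-N-methylpropanamide F1, itself made in one step from commercial ethyl (S)-2-[(tert-butyldimethylsilyl)oxy]propanoate with MeNH(OMe)·HCl and i-PrMgCl. This gives (2S)-2-[(tert-butyldimethylsilyl)oxy]-1-(3,4,5-trimethoxyphenyl)propan-1-one F2. HF·pyridine releases (2S)-2-hydroxy-1-(3,4,5-trimethoxyphenyl)propan-1-one F3. Mitsunobu reaction of F3 with 5 (PPh3, DIAD, inversion) gives methyl 3,5-dihydroxy-4-{[(2R)-1-oxo-1-(3,4,5-trimethoxyphenyl)propan-2-yl]oxy}benzoate F4. NaBH4 in MeOH at low temperature reduces the ketone to methyl 3,5-dihydroxy-4-{[(2R)-1-hydroxy-1-(3,4,5-trimethoxyphenyl)propan-2-yl]oxy}benzoate F5, either C1 epimer being usable. Catalytic TsOH in CH2Cl2 then ionises the benzylic alcohol and closes the ring to 7.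

**Step 2.** The most likely failure is elimination of the activated secondary, homobenzylic alcohol to the conjugated alkene, outrunning substitution by a flanked and weakly nucleophilic phenoxide. Alkylation at a 3-hydroxyl, or tying-up of the phosphonium reagent by the vicinal hydroxyls of 5 as a cyclic phosphorane, would also lower the conversion. The fallback separates activation from substitution. It sets out from 4, which MsCl and Et3N convert into (2S)-1-(3,4,5-trimethoxyphenyl)propan-2-yl methanesulfonate F6. The mono-potassium salt of 5 (one equivalent of K2CO3, DMF, 50–60 °C), in which only the 4-hydroxyl is deprotonated, displaces the sulfonate with inversion, and the route is rejoined at 6.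

**Step 6.** The most likely failure is incomplete oxidation on the MnO2 surface, or erosion of E selectivity when the ylide reacts in the heterogeneous mixture, together with loss of polar material by adsorption. The fallback is stepwise and uses a phosphonate carbanion. It sets out from 9, which is oxidised with MnO2 alone and aldehyde 10 isolated. Horner–Wadsworth–Emmons olefination with triethyl phosphonoacetate and NaH in THF at 0 °C then returns to 11. No new compound arises.

**Step 7.** The most likely failure is conjugate or over-reduction to the saturated alcohol, or ionisation of the electron-rich cinnamyl alcohol (and of the C2 benzylic ether) by Lewis-acidic aluminium species during work-up. The fallback avoids aluminium hydrides at the last stage. It sets out from 9, oxidised to isolated aldehyde 10 as above. Wittig reaction with (triphenylphosphoranylidene)acetaldehyde gives (2E)-3-[(2R,3R)-5-methoxy-3-methyl-2-(3,4,5-trimethoxyphenyl)-2,3-dihydro-1,4-benzodioxin-7-yl]prop-2-enal F7. Luche reduction (NaBH4, CeCl3·7H2O, MeOH, 0 °C) then delivers 12 by clean 1,2-reduction.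

## Further compounds

F1 | step 3 | (2S)-2-[(tert-butyldimethylsilyl)oxy]-N-methoxy-N-methylpropanamide | C[C@H](O[Si](C)(C)C(C)(C)C)C(=O)N(C)OC
F2 | step 3 | (2S)-2-[(tert-butyldimethylsilyl)oxy]-1-(3,4,5-trimethoxyphenyl)propan-1-one | C[C@H](O[Si](C)(C)C(C)(C)C)C(=O)c1cc(OC)c(OC)c(OC)c1
F3 | step 3 | (2S)-2-hydroxy-1-(3,4,5-trimethoxyphenyl)propan-1-one | C[C@H](O)C(=O)c1cc(OC)c(OC)c(OC)c1
F4 | step 3 | methyl 3,5-dihydroxy-4-{[(2R)-1-oxo-1-(3,4,5-trimethoxyphenyl)propan-2-yl]oxy}benzoate | C[C@@H](Oc1c(O)cc(cc1O)C(=O)OC)C(=O)c1cc(OC)c(OC)c(OC)c1
F5 | step 3 | methyl 3,5-dihydroxy-4-{[(2R)-1-hydroxy-1-(3,4,5-trimethoxyphenyl)propan-2-yl]oxy}benzoate (C1 epimers) | C[C@@H](Oc1c(O)cc(cc1O)C(=O)OC)C(O)c1cc(OC)c(OC)c(OC)c1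
F6 | step 2 | (2S)-1-(3,4,5-trimethoxyphenyl)propan-2-yl methanesulfonate | C[C@H](OS(C)(=O)=O)Cc1cc(OC)c(OC)c(OC)c1
F0 | step 6 | none | none
F7 | step 7 | (2E)-3-[(2R,3R)-5-methoxy-3-methyl-2-(3,4,5-trimethoxyphenyl)-2,3-dihydro-1,4-benzodioxin-7-yl]prop-2-enal | O=C/C=C/c1cc(OC)c2O[C@H](C)[C@@H](c3cc(OC)c(OC)c(OC)c3)Oc2c1
A1 | alternative 1 | (2R,3R)-3-methyl-5-oxo-2-(3,4,5-trimethoxyphenyl)-2,3-dihydro-5H-pyrano[3,4-b][1,4]dioxine-7-carbaldehyde | O=CC1=CC2=C(C(=O)O1)O[C@H](C)[C@@H](c1cc(OC)c(OC)c(OC)c1)O2
A2 | alternative 1 | 1,1-dimethoxyethene | C=C(OC)OC
A3 | alternative 1 | (2R,3R)-5-methoxy-3-methyl-2-(3,4,5-trimethoxyphenyl)-2,3-dihydro-1,4-benzodioxine-7-carbaldehyde (identical with 10) | O=Cc1cc(OC)c2O[C@H](C)[C@@H](c3cc(OC)c(OC)c(OC)c3)Oc2c1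
A4 | alternative 2 | (1R,2R)-1-(3,4,5-trimethoxyphenyl)propane-1,2-diol | O[C@H](c1cc(OC)c(OC)c(OC)c1)[C@@H](C)O
A5 | alternative 2 | trimethyl({[(1R,2R)-1-(ethynyloxy)-1-(3,4,5-trimethoxyphenyl)propan-2-yl]oxy}ethynyl)silane | C#CO[C@H](c1cc(OC)c(OC)c(OC)c1)[C@@H](C)OC#C[Si](C)(C)C
A6 | alternative 2 | methyl prop-2-ynoate (methyl propiolate) | C#CC(=O)OC
A7 | alternative 2 | methyl (2R,3R)-3-methyl-2-(3,4,5-trimethoxyphenyl)-5-(trimethylsilyl)-2,3-dihydro-1,4-benzodioxine-7-carboxylate | COC(=O)c1cc([Si](C)(C)C)c2O[C@H](C)[C@@H](c3cc(OC)c(OC)c(OC)c3)Oc2c1
A8 | alternative 3 | (1R,2R)-1-[(tert-butyldimethylsilyl)oxy]-1-(3,4,5-trimethoxyphenyl)propan-2-ol | CC(C)(C)[Si](C)(C)O[C@H](c1cc(OC)c(OC)c(OC)c1)[C@@H](C)O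
A9 | alternative 3 | methyl 4-diazo-3,5-dioxocyclohexane-1-carboxylate | COC(=O)C1CC(=O)C(=[N+]=[N-])C(=O)C1
A10 | alternative 3 | methyl (2R,3R)-3-methyl-5-oxo-2-(3,4,5-trimethoxyphenyl)-2,3,5,6,7,8-hexahydro-1,4-benzodioxine-7-carboxylate (C7 epimers) | COC(=O)C1CC(=O)C2=C(C1)O[C@H](c1cc(OC)c(OC)c(OC)c1)[C@@H](C)O2
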